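The eudesmane is cut at C5–C10, the bond that rings A and B share, so the decalin unfolds to a ten-membered ring that holds a C1–C10 trans-epoxide transannular to an E-configured C4=C5 alkene. In step 14 single-electron transfer from Cp2TiCl breaks the C10–O bond and the tertiary C10 radical bonds to C5. This one operation creates C5–C10, closes both six-membered rings, sets C5 and C10, leaves O1 untouched on C1 and delivers the C4=C15 alkene that later takes O4 and O15. Precursor 16 is the (4E)-1,10-epoxygermacr-4-ene with 6-OTES, 7-isopropyl and 9-OTBS, built from geranyl acetate by asymmetric epoxidation, allylboration and an allylative macrocyclisation.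

Key step: step 14

Remark: germacrane/eudesmane numbering is used for all intermediates (C14 = methyl on C10, C15 = carbon on C4; C12/C13 = isopropyl carbons).
Remark: in 16, O9 stays a bulky silyl ether (a poor β-leaving group next to the C10 radical) and O6 is capped so that no O–H sits next to the C4 radical.

Step 1
Reactants: 1 geranyl acetate
Product: 2 (2E,6E)-8-hydroxygeranyl acetate
Conditions: SeO2 (cat.), tBuOOH, salicylic acid (cat.), CH2Cl2, rt
Reagents that add atoms: tert-butyl hydroperoxide, CC(C)(C)OO
Why: Catalytic SeO2 allylic oxidation (ene reaction followed by [2,3]-sigmatropic shift, with tBuOOH as terminal oxidant) should attack the E-methyl group of the electron-richer 6,7-alkene, because the 2,3-alkene is deactivated by the allylic acetate, and it creates no stereocentre.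

Step 2
Reactants: 2 (2E,6E)-8-hydroxygeranyl acetate
Product: 3 (6S,7S)-6,7-epoxy-8-hydroxygeranyl acetate
Conditions: Ti(OiPr)4, L-(+)-diethyl tartrate, tBuOOH, 4 Å molecular sieves, CH2Cl2, −20 °C
Reagents that add atoms: tert-butyl hydroperoxide, CC(C)(C)OO
Why: Sharpless asymmetric epoxidation of the free allylic alcohol, in which the L-(+)-tartrate complex should deliver oxygen to the face that gives the (S,S)-epoxide (future C1 and C10), while the alkene next to the acetate cannot bind titanium and stays intact.

Step 3
Reactants: 3 (6S,7S)-6,7-epoxy-8-hydroxygeranyl acetate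
Product: 4 epoxy aldehyde
Conditions: IBX, DMSO, rt
Reagents that add atoms: none
Why: IBX oxidation of the primary alcohol to the aldehyde, whose α-carbon is quaternary so that neither epoxide stereocentre can epimerise.

Step 4
Reactants: 4 epoxy aldehyde
Product: 6 epoxy homoallylic alcohol (9R), via borinate ester 5 (not isolated)
Conditions: (+)-Ipc2B(allyl), Et2O, −78 °C; then H2O2, pH 7 phosphate buffer, MeOH, 0 °C
Reagents that add atoms: (+)-B-allyldiisopinocampheylborane, C=CCB([C@H]1C[C@H]2C[C@@H]([C@@H]1C)C2(C)C)[C@H]1C[C@H]2C[C@@H]([C@@H]1C)C2(C)C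
Why: Brown asymmetric allylboration through a closed chair transition state, in which the isopinocampheyl groups of the (−)-α-pinene-derived reagent choose the aldehyde face and should set C9 as R (threo to the oxirane oxygen) under reagent control, after which buffered peroxide cleaves the B–O bond without hydrolysing the acetate.

Step 5
Reactants: 6 epoxy homoallylic alcohol (9R)
Product: 7 9-O-TBS ether
Conditions: TBSOTf, 2,6-lutidine, CH2Cl2, −78 to 0 °C
Reagents that add atoms: tert-butyldimethylsilyl triflate, CC(C)(C)[Si](C)(C)OS(=O)(=O)C(F)(F)F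
Why: Silylation of the hindered secondary alcohol with a silyl triflate and a hindered base, which changes no stereocentre and installs the group that O9 keeps until the last step.

Step 6
Reactants: 7 9-O-TBS ether; 8 methacrolein
Product: 9 (E)-enal
Conditions: second-generation Hoveyda–Grubbs catalyst (H2IMes)Cl2Ru(=CH-C6H4-2-OiPr) (5 mol%), 8 in excess, CH2Cl2, 40 °C
Reagents that add atoms: none
Why: Olefin cross-metathesis of the terminal alkene with methacrolein should give the E-configured trisubstituted enal under thermodynamic control, the trisubstituted alkene and the epoxide being inert to the ruthenium carbene.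

Step 7
Reactants: 9 (E)-enal
Product: 10 allylic alcohol
Conditions: NaBH4, MeOH, −20 °C
Reagents that add atoms: none
Why: Chemoselective 1,2-reduction of the α-branched enal by borohydride at low temperature, which is much faster than attack on the acetate or the epoxide.

Step 8
Reactants: 10 allylic alcohol
Product: 11 allylic chloride
Conditions: N-chlorosuccinimide, Me2S, CH2Cl2, −20 to 0 °C
Reagents that add atoms: N-chlorosuccinimide, O=C1CCC(=O)N1Cl
Why: Corey–Kim chlorination, in which the alkoxysulfonium ion is displaced by chloride in an SN2 sense at the primary allylic carbon, so the E-alkene is not transposed and the acid-free medium spares the epoxide.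

Step 9
Reactants: 11 allylic chloride
Product: 12 hydroxy chloride
Conditions: iBu2AlH, CH2Cl2, −78 °C
Reagents that add atoms: none
Why: Reductive cleavage of the acetate by the aluminium hydride at −78 °C, a temperature at which the allylic chloride and the trisubstituted epoxide should not react.

Step 10
Reactants: 12 hydroxy chloride
Product: 13 chloro enal
Conditions: MnO2, CH2Cl2, rt
Reagents that add atoms: none
Why: MnO2 oxidation is selective for the allylic alcohol and should give the E-enal without touching the allylic chloride or the epoxide.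

Step 11
Reactants: 13 chloro enal
Product: 14 epoxygermacradienol
Conditions: Pd(PPh3)4 (10 mol%), Et2Zn, K2CO3, DMA, rt, slow addition to 0.005 M
Reagents that add atoms: none
Why: Palladium-catalysed umpolung allylation, in which zerovalent palladium ionises the allylic chloride, Et2Zn turns the π-allylpalladium into an allylzinc species and this adds through its γ-carbon to the aldehyde in a six-membered chair transition state, forming C6–C7 and the ten-membered ring with O6 anti to C8; the sense relative to C9 should follow from the transition state that keeps 9-OTBS, the isopropenyl group and O6 pseudo-equatorial on the forming ring (6S,7R).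

Step 12
Reactants: 14 epoxygermacradienol
Product: 15 epoxygermacrenol
Conditions: H2 (1 atm), RhCl(PPh3)3 (10 mol%), benzene, rt
Reagents that add atoms: none
Why: Homogeneous hydrogenation with RhCl(PPh3)3 reduces the 1,1-disubstituted isopropenyl alkene far faster than the trisubstituted ring alkene and leaves the epoxide alone, and it creates no stereocentre (C6 becomes R only because the CIP ranking changes).

Step 13
Reactants: 15 epoxygermacrenol
Product: 16 (4E)-1,10-epoxygermacr-4-ene 6-O-TES 9-O-TBS
Conditions: Et3SiCl, imidazole, DMAP (cat.), DMF, rt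
Reagents that add atoms: chlorotriethylsilane, CC[Si](Cl)(CC)CC
Why: Silylation of O6 with the silyl chloride under basic conditions, chosen over a Lewis-acidic silyl triflate because the epoxygermacrene cyclises under acid.

Step 14
Reactants: 16 (4E)-1,10-epoxygermacr-4-ene 6-O-TES 9-O-TBS
Product: 17 trans-eudesm-4(15)-en-1-ol 6-O-TES 9-O-TBS
Conditions: Cp2TiCl2 (2.5 equiv), Mn dust (8 equiv), THF, rt, Ar, slow addition of 16; aqueous NaH2PO4 work-up
Reagents that add atoms: none
Why: Electron transfer from Cp2TiCl (trivalent titanium, generated in the flask by Mn reduction of Cp2TiCl2) to the oxirane breaks the C10–O bond because that gives the tertiary radical, and O1 remains on C1 as a tetravalent titanium alkoxide, so C1 keeps its configuration. This is titanocene-mediated reductive epoxide opening with radical cyclisation (Nugent–RajanBabu chemistry), used here in its transannular form, which is established for 1,10-epoxygermacr-4-enes. The C10 radical bonds to C5 of the alkene lying across the ten-membered ring, a closure that is 6-exo-trig for ring B (C4 stays outside) and 6-endo-trig for ring A (C4 and C5 both end up inside), and the new tertiary C4 radical is trapped by a second Cp2TiCl and eliminates Cp2Ti(H)Cl towards the C15 methyl group, the least hindered source of a β-hydrogen, to leave the C4=C15 alkene. C10 is controlled by the ring, since only the radical lobe that points into the macrocycle, on the side away from the former C10–O bond, can reach C5, so C14 ends up cis to O1 and O9. C5 is controlled by the E geometry of C4=C5 within the crossed chair–chair-like conformer, which the pseudo-equatorial 6-OTES, 7-isopropyl and 9-OTBS groups favour and which puts H5 anti to C14 (trans-decalin). The step needs cyclisation to outrun reduction of the C10 radical and loss of the neighbouring O9 group, which the transannular proximity of C5, the slow capture of a hindered tertiary radical by titanium and the poor leaving-group ability of the bulky silyl ether should secure, while the silyl cap on O6 removes a hydroxyl that could pass a hydrogen atom to C4.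

Step 15
Reactants: 17 trans-eudesm-4(15)-en-1-ol 6-O-TES 9-O-TBS
Product: 18 1,9-bis-O-TBS 6-O-TES eudesm-4(15)-ene
Conditions: TBSOTf, 2,6-lutidine, CH2Cl2, 0 °C
Reagents that add atoms: tert-butyldimethylsilyl triflate, CC(C)(C)[Si](C)(C)OS(=O)(=O)C(F)(F)F
Why: Silylation of the equatorial secondary O1–H with the silyl triflate, so that O1 cannot enter the later orthoester exchange.

Step 16
Reactants: 18 1,9-bis-O-TBS 6-O-TES eudesm-4(15)-ene
Product: 19 1,9-bis-O-TBS eudesm-4(15)-en-6-ol
Conditions: PPTS (cat.), MeOH/CH2Cl2 (1:1), 0 °C to rt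
Reagents that add atoms: none
Why: Acid-catalysed methanolysis cleaves the triethylsilyl ether much faster than the two hindered tert-butyldimethylsilyl ethers, which frees O6 alone.

Step 17
Reactants: 19 1,9-bis-O-TBS eudesm-4(15)-en-6-ol
Product: 20 1,9-bis-O-TBS eudesmane-4,6,15-triol
Conditions: OsO4 (5 mol%), N-methylmorpholine N-oxide, acetone/H2O, rt
Reagents that add atoms: N-methylmorpholine N-oxide, C[N+]1([O-])CCOCC1; water, O
Why: Upjohn dihydroxylation, in which OsO4 adds in a [3+2] sense to the exocyclic C4=C15 alkene from the face opposite the axial C14 methyl group, so that O4 becomes equatorial and trans to C14 and C15 axial (C4 S).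

Step 18
Reactants: 21 (E)-cinnamonitrile
Product: 22 methyl (E)-cinnamimidate hydrochloride
Conditions: HCl (gas), MeOH (1.1 equiv), Et2O, 0 °C
Reagents that add atoms: methanol, CO; hydrogen chloride, Cl
Why: Pinner reaction, in which HCl activates the nitrile for addition of methanol and the imidate hydrochloride crystallises, the E alkene being untouched.

Step 19
Reactants: 22 methyl (E)-cinnamimidate hydrochloride
Product: 23 trimethyl orthocinnamate
Conditions: MeOH (excess), hexane, rt
Reagents that add atoms: methanol, CO
Why: Pinner orthoester synthesis, in which methanolysis of the imidate salt replaces nitrogen by two further methoxy groups and NH4Cl precipitates.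

Step 20
Reactants: 20 1,9-bis-O-TBS eudesmane-4,6,15-triol; 23 trimethyl orthocinnamate
Product: 24 1,9-bis-O-TBS orthoester
Conditions: CSA (cat.), 5 Å molecular sieves, CH2Cl2, rt
Reagents that add atoms: none
Why: Acid-catalysed orthoester exchange, in which primary O15, tertiary O4 and secondary O6 of the 1,2,4-triol replace the three methoxy groups one after another via dialkoxycarbenium ions and removal of methanol drives formation of the 2,7,8-trioxabicyclo[3.2.1]octane, whose orthoester carbon can only take the configuration the cage allows (S).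

Step 21
Reactants: 24 1,9-bis-O-TBS orthoester
Product: 25 CNP0252898.1
Conditions: Bu4NF, THF, 50 °C
Reagents that add atoms: none
Why: Fluoride-mediated desilylation of O1 and O9 under basic conditions, which the acid-labile orthoester tolerates.

Compound list
1 | geranyl acetate, (2E)-3,7-dimethylocta-2,6-dien-1-yl acetate | CC(C)=CCC/C(C)=C/COC(C)=O | starting material
2 | (2E,6E)-8-hydroxy-3,7-dimethylocta-2,6-dien-1-yl acetate | OC/C(C)=C/CC/C(C)=C/COC(C)=O | intermediate
3 | (2E)-5-[(2S,3S)-3-(hydroxymethyl)-3-methyloxiran-2-yl]-3-methylpent-2-en-1-yl acetate | OC[C@]1(C)O[C@H]1CC/C(C)=C/COC(C)=O | intermediate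
4 | (2E)-5-[(2S,3R)-3-formyl-3-methyloxiran-2-yl]-3-methylpent-2-en-1-yl acetate | O=C[C@]1(C)O[C@H]1CC/C(C)=C/COC(C)=O | intermediate
5 | O-diisopinocampheylborinate of 6 (boron on O9) | C=CC[C@@H](OB([C@H]1C[C@H]2C[C@@H]([C@@H]1C)C2(C)C)[C@H]1C[C@H]2C[C@@H]([C@@H]1C)C2(C)C)[C@]1(C)O[C@H]1CC/C(C)=C/COC(C)=O | intermediate
6 | (2E)-5-[(2S,3S)-3-[(1R)-1-hydroxybut-3-en-1-yl]-3-methyloxiran-2-yl]-3-methylpent-2-en-1-yl acetate | C=CC[C@@H](O)[C@]1(C)O[C@H]1CC/C(C)=C/COC(C)=O | intermediate
7 | (2E)-5-[(2S,3R)-3-[(1R)-1-[(tert-butyldimethylsilyl)oxy]but-3-en-1-yl]-3-methyloxiran-2-yl]-3-methylpent-2-en-1-yl acetate | C=CC[C@@H](O[Si](C)(C)C(C)(C)C)[C@]1(C)O[C@H]1CC/C(C)=C/COC(C)=O | intermediate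
8 | methacrolein, 2-methylprop-2-enal | CC(=C)C=O | starting material
9 | (2E)-5-[(2S,3R)-3-[(1R,3E)-1-[(tert-butyldimethylsilyl)oxy]-4-methyl-5-oxopent-3-en-1-yl]-3-methyloxiran-2-yl]-3-methylpent-2-en-1-yl acetate | O=C/C(C)=C/C[C@@H](O[Si](C)(C)C(C)(C)C)[C@]1(C)O[C@H]1CC/C(C)=C/COC(C)=O | intermediate
10 | (2E)-5-[(2S,3R)-3-[(1R,3E)-1-[(tert-butyldimethylsilyl)oxy]-5-hydroxy-4-methylpent-3-en-1-yl]-3-methyloxiran-2-yl]-3-methylpent-2-en-1-yl acetate | OC/C(C)=C/C[C@@H](O[Si](C)(C)C(C)(C)C)[C@]1(C)O[C@H]1CC/C(C)=C/COC(C)=O | intermediate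
11 | (2E)-5-[(2S,3R)-3-[(1R,3E)-1-[(tert-butyldimethylsilyl)oxy]-5-chloro-4-methylpent-3-en-1-yl]-3-methyloxiran-2-yl]-3-methylpent-2-en-1-yl acetate | ClC/C(C)=C/C[C@@H](O[Si](C)(C)C(C)(C)C)[C@]1(C)O[C@H]1CC/C(C)=C/COC(C)=O | intermediate
12 | (2E)-5-[(2S,3R)-3-[(1R,3E)-1-[(tert-butyldimethylsilyl)oxy]-5-chloro-4-methylpent-3-en-1-yl]-3-methyloxiran-2-yl]-3-methylpent-2-en-1-ol | ClC/C(C)=C/C[C@@H](O[Si](C)(C)C(C)(C)C)[C@]1(C)O[C@H]1CC/C(C)=C/CO | intermediate
13 | (2E)-5-[(2S,3R)-3-[(1R,3E)-1-[(tert-butyldimethylsilyl)oxy]-5-chloro-4-methylpent-3-en-1-yl]-3-methyloxiran-2-yl]-3-methylpent-2-enal | ClC/C(C)=C/C[C@@H](O[Si](C)(C)C(C)(C)C)[C@]1(C)O[C@H]1CC/C(C)=C/C=O | intermediate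
14 | (1S,4E,6S,7R,9R,10R)-9-[(tert-butyldimethylsilyl)oxy]-1,10-epoxygermacra-4,11-dien-6-ol | C=C(C)[C@H]1C[C@@H](O[Si](C)(C)C(C)(C)C)[C@]2(C)O[C@H]2CC/C(C)=C/[C@@H]1O | intermediate
15 | (1S,4E,6R,7R,9R,10R)-9-[(tert-butyldimethylsilyl)oxy]-1,10-epoxygermacr-4-en-6-ol | CC(C)[C@H]1C[C@@H](O[Si](C)(C)C(C)(C)C)[C@]2(C)O[C@H]2CC/C(C)=C/[C@@H]1O | intermediate
16 | (1S,4E,6R,7R,9R,10R)-9-[(tert-butyldimethylsilyl)oxy]-1,10-epoxy-6-[(triethylsilyl)oxy]germacr-4-ene | CC(C)[C@H]1C[C@@H](O[Si](C)(C)C(C)(C)C)[C@]2(C)O[C@H]2CC/C(C)=C/[C@@H]1O[Si](CC)(CC)CC | intermediate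
17 | (1S,5R,6R,7R,9R,10S)-9-[(tert-butyldimethylsilyl)oxy]-6-[(triethylsilyl)oxy]eudesm-4(15)-en-1-ol (trans-decalin) | CC(C)[C@H]1C[C@@H](O[Si](C)(C)C(C)(C)C)[C@@]2(C)[C@H]([C@@H]1O[Si](CC)(CC)CC)C(=C)CC[C@@H]2O | intermediate
18 | (1S,5R,6R,7R,9R,10S)-1,9-bis[(tert-butyldimethylsilyl)oxy]-6-[(triethylsilyl)oxy]eudesm-4(15)-ene | CC(C)[C@H]1C[C@@H](O[Si](C)(C)C(C)(C)C)[C@@]2(C)[C@H]([C@@H]1O[Si](CC)(CC)CC)C(=C)CC[C@@H]2O[Si](C)(C)C(C)(C)C | intermediate
19 | (1S,5R,6R,7R,9R,10S)-1,9-bis[(tert-butyldimethylsilyl)oxy]eudesm-4(15)-en-6-ol | CC(C)[C@H]1C[C@@H](O[Si](C)(C)C(C)(C)C)[C@@]2(C)[C@H]([C@@H]1O)C(=C)CC[C@@H]2O[Si](C)(C)C(C)(C)C | intermediate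
20 | (1S,4S,5R,6R,7R,9R,10S)-1,9-bis[(tert-butyldimethylsilyl)oxy]eudesmane-4,6,15-triol | CC(C)[C@H]1C[C@@H](O[Si](C)(C)C(C)(C)C)[C@@]2(C)[C@H]([C@@H]1O)[C@](O)(CO)CC[C@@H]2O[Si](C)(C)C(C)(C)C | intermediate
21 | (E)-cinnamonitrile, (2E)-3-phenylprop-2-enenitrile | N#C/C=C/c1ccccc1 | starting material
22 | methyl (2E)-3-phenylprop-2-enimidate hydrochloride | COC(=[NH2+])/C=C/c1ccccc1.[Cl-] | intermediate
23 | trimethyl orthocinnamate, (E)-(3,3,3-trimethoxyprop-1-en-1-yl)benzene | COC(OC)(OC)/C=C/c1ccccc1 | intermediate
24 | (1S,4S,5R,6R,7R,9R,10S)-1,9-bis[(tert-butyldimethylsilyl)oxy]eudesmane-4,6,15-triyl (E)-orthocinnamate (orthoester carbon S) | CC(C)[C@H]1C[C@@H](O[Si](C)(C)C(C)(C)C)[C@@]2(C)[C@@H]3[C@@H]1O[C@]1(/C=C/c4ccccc4)OC[C@@]3(CC[C@@H]2O[Si](C)(C)C(C)(C)C)O1 | intermediate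
25 | CNP0252898.1, (1S,4S,5R,6R,7R,9R,10S)-eudesmane-1,4,6,9,15-pentol 4,6,15-(E)-orthocinnamate (orthoester carbon S) | CC(C)[C@H]1C[C@@H](O)[C@@]2(C)[C@@H]3[C@@H]1O[C@]1(/C=C/c4ccccc4)OC[C@@]3(CC[C@@H]2O)O1 | target

Total step count: 21. Longest linear sequence: 19 steps (steps 1–17, 20 and 21, from geranyl acetate); steps 18 and 19 prepare the orthoester reagent.

Steps most likely to fail

Step 14. After the oxirane opens, the C10 radical may be reduced by a second titanium before it cyclises, which would expel the O9 silyloxy group, or the C4 radical may terminate without regiocontrol. The fallback replaces the radical by a cation and sets out from 16. A Lewis acid (BF3·OEt2, CH2Cl2, −78 °C) opens the epoxide at C10, and the cation closes onto C5 through the same crossed conformer and loses a proton. This known acid-promoted transannular cyclisation of 1,10-epoxygermacrenes would give the exocyclic alkene together with the endocyclic Δ3 double-bond isomer F1. After separation on AgNO3-impregnated silica the route is rejoined at 17.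

Step 11. Intermolecular allylation (oligomers) may compete with ring closure, and the face of the aldehyde taken up relative to C9 rests on substrate control alone. The fallback closes a larger ring first and then contracts it, setting out from 12. Intramolecular Williamson etherification (NaH, THF, high dilution) joins O6 to C12 and gives the thirteen-membered cyclic diallyl ether F2. A [2,3]-Wittig ring contraction (nBuLi, THF, −78 °C) then deprotonates C6, forms C6–C7 and releases O6 as the alkoxide. With the trans arrangement expected from the folded five-membered transition state this should give the same epoxygermacradienol, and the route is rejoined at 14.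

Step 20. The exchange may stop at a monocyclic mixed orthoester that collapses to a hydroxy ester on work-up, and reagent 23 may be hard to obtain free of amide. The fallback builds the orthoester from an ester and sets out from 20. The primary O15–H is acylated with (E)-cinnamoyl chloride (2,4,6-collidine, CH2Cl2, −20 °C) to the 15-O-cinnamate F3. Acid-catalysed cyclodehydration (CSA, benzene, reflux with azeotropic removal of water) then closes O4 and O6 onto the acyl carbon through the 2-styryl-1,3-dioxolan-2-ylium ion. The route is rejoined at 24.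

Further compounds
F1 | step 14 | (1S,5R,6R,7R,9R,10S)-9-[(tert-butyldimethylsilyl)oxy]-6-[(triethylsilyl)oxy]eudesm-3-en-1-ol | CC(C)[C@H]1C[C@@H](O[Si](C)(C)C(C)(C)C)[C@@]2(C)[C@H]([C@@H]1O[Si](CC)(CC)CC)C(C)=CC[C@@H]2O
F2 | step 11 | thirteen-membered cyclic diallyl ether of 12 (O6 bonded to C12; both alkenes E; epoxide and 9-OTBS unchanged) | O1C/C(C)=C/C[C@@H](O[Si](C)(C)C(C)(C)C)[C@]2(C)O[C@H]2CC/C(C)=C/C1
F3 | step 20 | 15-O-[(E)-cinnamoyl] derivative of 20 | CC(C)[C@H]1C[C@@H](O[Si](C)(C)C(C)(C)C)[C@@]2(C)[C@H]([C@@H]1O)[C@](O)(COC(=O)/C=C/c1ccccc1)CC[C@@H]2O[Si](C)(C)C(C)(C)C
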